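**Plan**
- Retrosynthetic cuts, in order: the C8 tiglate and the C15 silyl ether; the C11=C13 methylene; the C7–C11 bond of the γ-lactone (back to a C6 acetate and a cis-7,8-epoxide); the C7=C8 alkene (metathesis); the O–C3 bond of the furanone; C1–C2 (acetylide plus Weinreb amide); C3–C4 (Negishi coupling).
- Feature used: the γ-lactone fused at C6–C7 of the ten-membered ring has its oxygen on C6, its α-carbon C11 on C7 and a separate oxygen on the adjacent C8. This is the pattern left when the enolate of a C6-bound acetate opens a cis-7,8-epoxide at C7.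
- Forward: an amide fragment (C1, C8–C10, C14) and an enyne fragment (C2–C7, C15) are joined at C1–C2. The furanone ring closes first (gold, O–C3), the ten-membered ring second (metathesis, C7=C8), the lactone ring last (key step); then methylenation, tigloylation, desilylation.
- Stereochemistry: C10 from (S)-lactic acid by anti-alkylation of its pivalaldehyde acetal; C6 from a lipase resolution; C4=C5 from trans-hydroalumination/iodination; C7=C8 Z from ring size; C7 and C8 from hydroxyl-directed syn-epoxidation and inversion at C7 in the epoxide opening.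

Key step: step 15

Remark: the bicyclic compounds are numbered as germacranes (C1 ketone, ring oxygen between C3 and C10, C4=C5 with C15 on C4, lactone oxygen on C6, lactone carbons C11–C13); compounds 19–21 lack C11–C13.
Assumption: the lipase follows the usual size rule for secondary carbinols and acetylates the (R)-enynol.

Step 1
Reactants: 1 (S)-lactic acid
Product: 2 (2S,5S)-2-tert-butyl-5-methyl-1,3-dioxolan-4-one (cis)
Conditions: t-BuCHO, TsOH·H2O (cat.), H2SO4 (cat.), pentane, reflux with water separator; crystallisation from pentane, −78 °C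
Reagents that add atoms: pivalaldehyde, CC(C)(C)C=O
Why: Acid-catalysed acetalisation of the α-hydroxy acid; the acetal carbon is set under equilibrating conditions cis to the methyl group and the cis isomer is purified by crystallisation (first stage of self-regeneration of a stereocentre).

Step 2
Reactants: 2 (2S,5S)-2-tert-butyl-5-methyl-1,3-dioxolan-4-one
Product: 4 (2S,5R)-5-allyl-2-tert-butyl-5-methyl-1,3-dioxolan-4-one, via lithium enolate 3 (not isolated)
Conditions: LiN(i-Pr)2, THF, −78 °C; allyl bromide, −78 → −20 °C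
Reagents that add atoms: allyl bromide, C=CCBr
Why: Enolate alkylation in which the planar enolate is attacked anti to the tert-butyl group, so the quaternary centre (later C10) forms with allyl in the place of the former hydrogen.

Step 3
Reactants: 4 (2S,5R)-5-allyl-2-tert-butyl-5-methyl-1,3-dioxolan-4-one
Product: 5 (2R)-2-hydroxy-N-methoxy-N,2-dimethylpent-4-enamide
Conditions: MeNH(OMe)·HCl, i-PrMgCl, THF, −20 → 0 °C
Reagents that add atoms: N,O-dimethylhydroxylamine hydrochloride, CNOC.Cl
Why: Weinreb amide formation by aminolysis of the acetal-lactone with the magnesium amide, with loss of pivalaldehyde; the quaternary centre is not touched.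

Step 4
Reactants: 6 tert-butyldimethyl(prop-2-yn-1-yloxy)silane; 7 acrolein
Product: 9 rac-6-[(tert-butyldimethylsilyl)oxy]hex-1-en-4-yn-3-ol, via lithium acetylide 8 (not isolated)
Conditions: n-BuLi, THF, −78 °C; then 7, −78 °C; aq NH4Cl
Reagents that add atoms: none
Why: 1,2-Addition of a lithium acetylide to an enal; the carbinol centre (later C6) forms racemic and is resolved in step 5.

Step 5
Reactants: 9 rac-6-[(tert-butyldimethylsilyl)oxy]hex-1-en-4-yn-3-ol
Product: 10 (3S)-6-[(tert-butyldimethylsilyl)oxy]hex-1-en-4-yn-3-ol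
Conditions: Burkholderia cepacia lipase (Amano PS, immobilised), vinyl acetate, hexane, 30 °C, stopped just past half conversion; chromatography
Reagents that add atoms: none
Why: Lipase-catalysed kinetic resolution by enantioselective transesterification; with the substituted alkynyl group as the large and vinyl as the small substituent the (R)-alcohol should be acetylated, leaving the (S)-alcohol that carries the C6 configuration of the target.

Step 6
Reactants: 10 (3S)-6-[(tert-butyldimethylsilyl)oxy]hex-1-en-4-yn-3-ol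
Product: 12 (3S,4Z)-6-[(tert-butyldimethylsilyl)oxy]-5-iodohexa-1,4-dien-3-ol, via cyclic alkenylaluminate 11 (not isolated)
Conditions: NaAlH2(OCH2CH2OMe)2, THF, 0 °C; EtOAc; then I2, THF, −78 °C; aq Na2S2O3, aq potassium sodium tartrate
Reagents that add atoms: iodine, II
Why: Hydroxyl-directed trans-hydroalumination of a propargylic alcohol and iodinolysis with retention; hydride goes to C5 and aluminium, then iodine, to C4 cis to the carbinol carbon, which fixes the later C4=C5 geometry and leaves the carbinol centre unchanged.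

Step 7
Reactants: 12 (3S,4Z)-6-[(tert-butyldimethylsilyl)oxy]-5-iodohexa-1,4-dien-3-ol
Product: 13 (3S,4Z)-6-[(tert-butyldimethylsilyl)oxy]-5-iodo-3-[(triethylsilyl)oxy]hexa-1,4-diene
Conditions: Et3SiCl, imidazole, DMAP (cat.), CH2Cl2, 0 °C
Reagents that add atoms: chlorotriethylsilane, CC[Si](Cl)(CC)CC
Why: Silylation of a secondary alcohol; the triethylsilyl ether masks the C6 oxygen through the organometallic and gold steps and can later be removed beside the primary tert-butyldimethylsilyl ether.

Step 8
Reactants: 13 (3S,4Z)-6-[(tert-butyldimethylsilyl)oxy]-5-iodo-3-[(triethylsilyl)oxy]hexa-1,4-diene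
Product: 14 (3S,4E)-5-{[(tert-butyldimethylsilyl)oxy]methyl}-3-[(triethylsilyl)oxy]hepta-1,4-dien-6-yne
Conditions: HC≡CMgBr, ZnBr2, THF, 0 °C; then 13, Pd(PPh3)4 (5 mol %), THF, rt
Reagents that add atoms: ethynylmagnesium bromide, C#C[Mg]Br
Why: Negishi coupling of an alkenyl iodide with ethynylzinc bromide; the alkene geometry is retained, so the ethynyl group (C3, C2) stands cis to C6.

Step 9
Reactants: 14 (3S,4E)-5-{[(tert-butyldimethylsilyl)oxy]methyl}-3-[(triethylsilyl)oxy]hepta-1,4-dien-6-yne; 5 (2R)-2-hydroxy-N-methoxy-N,2-dimethylpent-4-enamide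
Product: 16 (4R,8E,10S)-8-{[(tert-butyldimethylsilyl)oxy]methyl}-4-hydroxy-4-methyl-10-[(triethylsilyl)oxy]dodeca-1,8,11-trien-6-yn-5-one, via lithium acetylide 15 (not isolated)
Conditions: 14 (2.2 equiv), n-BuLi (2.1 equiv), THF, −78 °C; then 5, −78 → 0 °C; aq NH4Cl; surplus 14 recovered
Reagents that add atoms: none
Why: Acylation of a lithium acetylide by a Weinreb amide, whose chelated adduct stops at the ketone; the first equivalent of acetylide is spent on the tertiary hydroxyl and returns as 14 on work-up, and no stereocentre is formed.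

Step 10
Reactants: 16 (the α′-hydroxy ynone)
Product: 17 (2R)-5-{(2Z,4S)-1-[(tert-butyldimethylsilyl)oxy]-4-[(triethylsilyl)oxy]hexa-2,5-dien-2-yl}-2-methyl-2-(prop-2-en-1-yl)furan-3(2H)-one
Conditions: (p-CF3C6H4)3PAuCl (5 mol %), AgOTf (5 mol %), toluene, rt
Reagents that add atoms: none
Why: Gold-catalysed 5-endo-dig cycloisomerisation of an α′-hydroxy ynone to a 3(2H)-furanone: the tertiary hydroxyl adds to the gold-bound alkyne at C3 and protodeauration gives the enone, while the silylated C6 oxygen cannot compete and no stereocentre changes.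

Step 11
Reactants: 17 (the furanone bis-silyl ether)
Product: 18 (2R)-5-{(2Z,4S)-1-[(tert-butyldimethylsilyl)oxy]-4-hydroxyhexa-2,5-dien-2-yl}-2-methyl-2-(prop-2-en-1-yl)furan-3(2H)-one
Conditions: PPTS (0.2 equiv), MeOH–CH2Cl2, 0 °C
Reagents that add atoms: none
Why: Acid-catalysed methanolysis of a silyl ether; the secondary triethylsilyl ether is cleaved much faster than the primary tert-butyldimethylsilyl ether.

Step 12
Reactants: 18 (the furanone dienol)
Product: 19 (6S,10R)-15-[(tert-butyldimethylsilyl)oxy]-6-hydroxy-3,10-epoxy-11,12,13-trinorgermacra-2,4Z,7Z-trien-1-one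
Conditions: second-generation Grubbs catalyst (H2IMes)(PCy3)Cl2Ru=CHPh (10 mol %), 1,4-benzoquinone (20 mol %), CH2Cl2 (1 mM), 40 °C
Reagents that add atoms: none
Why: Ring-closing olefin metathesis of the two monosubstituted alkenes with loss of ethene; the ten-membered carbocycle (nine-membered ring through the furanone oxygen) can only hold the Z alkene, the free allylic hydroxyl helps the catalyst load and benzoquinone suppresses alkene migration.

Step 13
Reactants: 19 (the macrocyclic Z-allylic alcohol)
Product: 20 (6R,7R,8S,10R)-15-[(tert-butyldimethylsilyl)oxy]-7,8-epoxy-6-hydroxy-3,10-epoxy-11,12,13-trinorgermacra-2,4Z-dien-1-one (cis-epoxide on the face of the 6-hydroxyl)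
Conditions: VO(acac)2 (5 mol %), t-BuOOH (1.5 equiv, decane solution), CH2Cl2, 0 °C → rt
Reagents that add atoms: tert-butyl hydroperoxide, CC(C)(C)OO
Why: Hydroxyl-directed epoxidation of an allylic alcohol: oxygen is passed within the vanadate ester of the C6 hydroxyl to the C7=C8 face on the side of that hydroxyl, as in medium-ring Z-cycloalkenols, which sets C7 and C8 (cis-epoxide, erythro to C6), while the conjugated, electron-poor C4=C5 bond should react more slowly.

Step 14
Reactants: 20 (the epoxy alcohol)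
Product: 21 6-O-acetate of 20 ((6R,7S,8S,10R) by the sequence rule; same spatial arrangement)
Conditions: Ac2O, pyridine, DMAP (cat.), CH2Cl2, 0 °C
Reagents that add atoms: acetic anhydride, CC(=O)OC(C)=O
Why: DMAP-catalysed acylation of a secondary alcohol under buffered conditions that leave the epoxide and all stereocentres untouched.

Step 15
Reactants: 21 (the macrocyclic cis-7,8-epoxide with C6 acetate)
Product: 24 (6R,7R,8S,10R)-15-[(tert-butyldimethylsilyl)oxy]-8-hydroxy-1-oxo-3,10-epoxy-13-norgermacra-2,4Z-dien-6,12-olide (trans-fused γ-lactone), via lithium enolate 22 (not isolated), via diethylaluminium enolate 23 (not isolated)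
Conditions: LiN(SiMe3)2 (1.1 equiv), THF, −78 °C; then Et2AlCl (1.2 equiv), −78 → −20 °C; cold aq potassium sodium tartrate
Reagents that add atoms: none
Why: LiN(SiMe3)2 removes an acetate α-proton, Et2AlCl converts the lithium enolate into the aluminium enolate and binds the epoxide oxygen, and the enolate carbon C11 attacks C7 from the side opposite the C7–O bond, forming C7–C11 and the γ-lactone and releasing the C8 oxygen as its aluminium alkoxide. The closest known reaction type is the Lewis-acid-assisted opening of epoxides by acetate enolates used for trans-lactone annulation, made intramolecular here through the ester of a 2,3-epoxy alcohol. The lactone ring closes in the 5-exo-tet mode (C11, C12, O, C6 and C7 in the ring, the breaking C7–O bond outside it). The one new stereocentre, C7, is fixed by the cis-epoxide through inversion, which puts C11 anti to the C6 oxygen (trans-fused lactone) and leaves C8 as set in step 13. The step needs attack at C7 in preference to 6-endo attack at C8, to conjugate addition at C5 of the dienone and to proton loss at C6; the three-atom tether, aluminium activation of the epoxide, a hard non-stabilised enolate at low temperature and a ring conformation with the C6–O and C7–O bonds antiperiplanar are what secure it.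

Step 16
Reactants: 24 (the 8-hydroxy lactone)
Product: 27 (6R,7R,8S,10R)-15-[(tert-butyldimethylsilyl)oxy]-8-hydroxy-1-oxo-3,10-epoxygermacra-2,4Z,11(13)-trien-6,12-olide, via Mannich base 25 (not isolated), via trimethylammonium iodide 26 (not isolated)
Conditions: LiN(SiMe3)2 (2.5 equiv), THF, −78 °C; CH2=NMe2+ I−, −78 → 0 °C; aq NH4Cl; then MeI, CH2Cl2–MeOH, rt; then aq NaHCO3, EtOAc, rt
Reagents that add atoms: N,N-dimethylmethyleneiminium iodide (Eschenmoser's salt), C=[N+](C)C.[I-]
Why: α-Methylenation of a lactone by Mannich reaction of its lithium enolate with Eschenmoser's salt, quaternisation and base-induced elimination of trimethylamine; the C8 hydroxyl is carried as its lithium alkoxide, and the C11 centre made in the Mannich step is erased again in the elimination.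

Step 17
Reactants: 27 (the 8-hydroxy α-methylene lactone)
Product: 28 8-O-[(E)-2-methylbut-2-enoyl] ester (tiglate) of 27
Conditions: tiglic acid, 2,4,6-Cl3C6H2COCl, Et3N, toluene, rt; then 27, DMAP, rt
Reagents that add atoms: tiglic acid, C/C=C(\C)C(=O)O
Why: Yamaguchi esterification: the mixed trichlorobenzoic anhydride of tiglic acid acylates the hindered C8 hydroxyl under DMAP catalysis, with retention at C8 and without change of the E geometry.

Step 18
Reactants: 28 (the 15-O-silyl tiglate)
Product: 29 lychnophorolide B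
Conditions: HF·pyridine, pyridine, THF, 0 °C → rt
Reagents that add atoms: none
Why: Fluoride-mediated cleavage of a primary silyl ether under buffered, weakly acidic conditions that spare the tiglate, the α-methylene lactone and the dienone.

**Compound list**
1 | (S)-lactic acid | C[C@H](O)C(=O)O | starting material
2 | (2S,5S)-2-tert-butyl-5-methyl-1,3-dioxolan-4-one | C[C@@H]1O[C@H](C(C)(C)C)OC1=O | intermediate
3 | lithium enolate of 2 | CC1=C(O[Li])O[C@@H](C(C)(C)C)O1 | intermediate
4 | (2S,5R)-5-allyl-2-tert-butyl-5-methyl-1,3-dioxolan-4-one | C[C@]1(CC=C)O[C@H](C(C)(C)C)OC1=O | intermediate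
5 | (2R)-2-hydroxy-N-methoxy-N,2-dimethylpent-4-enamide | C=CC[C@@](C)(O)C(=O)N(C)OC | intermediate
6 | tert-butyldimethyl(prop-2-yn-1-yloxy)silane | C#CCO[Si](C)(C)C(C)(C)C | starting material
7 | acrolein | C=CC=O | starting material
8 | lithium acetylide of 6 | [Li]C#CCO[Si](C)(C)C(C)(C)C | intermediate
9 | rac-6-[(tert-butyldimethylsilyl)oxy]hex-1-en-4-yn-3-ol | C=CC(O)C#CCO[Si](C)(C)C(C)(C)C | intermediate
10 | (3S)-6-[(tert-butyldimethylsilyl)oxy]hex-1-en-4-yn-3-ol | C=C[C@H](O)C#CCO[Si](C)(C)C(C)(C)C | intermediate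
11 | sodium cyclic alkenylaluminate (aluminium bound to the C6 oxygen and to C4, two 2-methoxyethoxy ligands) | [Na+].C=C[C@@H]1O[Al-](OCCOC)(OCCOC)C(CO[Si](C)(C)C(C)(C)C)=C1 | intermediate
12 | (3S,4Z)-6-[(tert-butyldimethylsilyl)oxy]-5-iodohexa-1,4-dien-3-ol | C=C[C@H](O)/C=C(\I)CO[Si](C)(C)C(C)(C)C | intermediate
13 | triethylsilyl ether of 12 | C=C[C@H](O[Si](CC)(CC)CC)/C=C(\I)CO[Si](C)(C)C(C)(C)C | intermediate
14 | (3S,4E)-5-{[(tert-butyldimethylsilyl)oxy]methyl}-3-[(triethylsilyl)oxy]hepta-1,4-dien-6-yne | C=C[C@H](O[Si](CC)(CC)CC)/C=C(\C#C)CO[Si](C)(C)C(C)(C)C | intermediate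
15 | lithium acetylide of 14 | C=C[C@H](O[Si](CC)(CC)CC)/C=C(\C#C[Li])CO[Si](C)(C)C(C)(C)C | intermediate
16 | (4R,8E,10S)-8-{[(tert-butyldimethylsilyl)oxy]methyl}-4-hydroxy-4-methyl-10-[(triethylsilyl)oxy]dodeca-1,8,11-trien-6-yn-5-one | C=CC[C@@](C)(O)C(=O)C#C/C(CO[Si](C)(C)C(C)(C)C)=C\[C@@H](O[Si](CC)(CC)CC)C=C | intermediate
17 | (2R)-5-{(2Z,4S)-1-[(tert-butyldimethylsilyl)oxy]-4-[(triethylsilyl)oxy]hexa-2,5-dien-2-yl}-2-methyl-2-(prop-2-en-1-yl)furan-3(2H)-one | C=CC[C@@]1(C)OC(=CC1=O)/C(CO[Si](C)(C)C(C)(C)C)=C\[C@@H](O[Si](CC)(CC)CC)C=C | intermediate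
18 | (2R)-5-{(2Z,4S)-1-[(tert-butyldimethylsilyl)oxy]-4-hydroxyhexa-2,5-dien-2-yl}-2-methyl-2-(prop-2-en-1-yl)furan-3(2H)-one | C=CC[C@@]1(C)OC(=CC1=O)/C(CO[Si](C)(C)C(C)(C)C)=C\[C@@H](O)C=C | intermediate
19 | macrocyclic Z-allylic alcohol, (6S,10R), 4Z,7Z, 15-O-TBS | O[C@@H]1/C=C(/CO[Si](C)(C)C(C)(C)C)C2=CC(=O)[C@@](C)(C/C=C\1)O2 | intermediate
20 | macrocyclic cis-7,8-epoxy 6-alcohol, (6R,7R,8S,10R), epoxide syn to 6-OH, 15-O-TBS | O[C@@H]1/C=C(/CO[Si](C)(C)C(C)(C)C)C2=CC(=O)[C@@](C)(C[C@@H]3O[C@H]13)O2 | intermediate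
21 | macrocyclic cis-7,8-epoxide with C6 acetate, 15-O-TBS | CC(=O)O[C@@H]1/C=C(/CO[Si](C)(C)C(C)(C)C)C2=CC(=O)[C@@](C)(C[C@@H]3O[C@H]13)O2 | intermediate
22 | lithium enolate of 21 | C=C(O[Li])O[C@@H]1/C=C(/CO[Si](C)(C)C(C)(C)C)C2=CC(=O)[C@@](C)(C[C@@H]3O[C@H]13)O2 | intermediate
23 | diethylaluminium enolate of 21 | C=C(O[Al](CC)CC)O[C@@H]1/C=C(/CO[Si](C)(C)C(C)(C)C)C2=CC(=O)[C@@](C)(C[C@@H]3O[C@H]13)O2 | intermediate
24 | 8-hydroxy macrocycle with saturated trans-fused lactone, (6R,7R,8S,10R), 15-O-TBS | C1C(=O)O[C@@H]2/C=C(/CO[Si](C)(C)C(C)(C)C)C3=CC(=O)[C@@](C)(C[C@H](O)[C@@H]12)O3 | intermediate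
25 | 11-(dimethylaminomethyl) lactone (Mannich base, C11 epimers) | CN(C)CC1C(=O)O[C@@H]2/C=C(/CO[Si](C)(C)C(C)(C)C)C3=CC(=O)[C@@](C)(C[C@H](O)[C@@H]12)O3 | intermediate
26 | trimethylammonium iodide of 25 | C[N+](C)(C)CC1C(=O)O[C@@H]2/C=C(/CO[Si](C)(C)C(C)(C)C)C3=CC(=O)[C@@](C)(C[C@H](O)[C@@H]12)O3.[I-] | intermediate
27 | 8-hydroxy α-methylene lactone, (6R,7R,8S,10R), 15-O-TBS | C=C1C(=O)O[C@@H]2/C=C(/CO[Si](C)(C)C(C)(C)C)C3=CC(=O)[C@@](C)(C[C@H](O)[C@@H]12)O3 | intermediate
28 | 8-O-tiglate of 27, 15-O-TBS | C=C1C(=O)O[C@@H]2/C=C(/CO[Si](C)(C)C(C)(C)C)C3=CC(=O)[C@@](C)(C[C@H](OC(=O)/C(C)=C/C)[C@@H]12)O3 | intermediate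
29 | lychnophorolide B, (6R,7R,8S,10R) | C=C1C(=O)O[C@@H]2/C=C(/CO)C3=CC(=O)[C@@](C)(C[C@H](OC(=O)/C(C)=C/C)[C@@H]12)O3 | target

**Count and risks**
Total step count: 18 (3 for the amide fragment, 5 for the enyne fragment, 10 after their union). Longest linear sequence: 15 steps (steps 4–18).

Step 15. What may go wrong: the non-stabilised enolate may add irreversibly to C5 of the dienone, the base may take the C6 proton instead of an acetate proton, or the freed C8 alkoxide may shift the acyl group (translactonisation) before the quench. The fallback sets out from 20 and returns at 27, replacing steps 14–16. Alcohol 20 is esterified with diethylphosphonoacetic acid (DCC, DMAP, CH2Cl2) to give phosphonoacetate F1. Its phosphonate-stabilised carbanion (KN(SiMe3)2, 1 equiv, THF, −78 °C, then Et2AlCl, slow warming to 0 °C) needs no excess of strong base and adds to C5 only reversibly. It opens the epoxide at C7 in the same 5-exo mode with inversion and gives α-phosphono lactone F2. Horner–Wadsworth–Emmons reaction of F2 with aqueous formaldehyde and K2CO3 in THF at 0 °C then brings in C13 and gives 27.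

Step 12. What may go wrong: metathesis is reversible, so the strained bicyclic Z,Z-diene may be re-opened and drained into dimers and oligomers, or ruthenium hydrides from catalyst decay may isomerise the doubly allylic alcohol to a ketone. The fallback sets out from 2 (with 6 as second component) and returns at 19; it closes the ring irreversibly at C6–C7 by a Nozaki–Hiyama–Kishi reaction.
- Amide side: enolate 3 from 2 is alkylated with (Z)-3-bromo-1-iodoprop-1-ene to give (Z)-iodoallyl dioxolanone F3, which Me3Al and MeNH(OMe)·HCl in CH2Cl2 open to iodoalkenyl Weinreb amide F4.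
- Enyne side: silyl ether 6 is hydroxymethylated (n-BuLi, paraformaldehyde, THF) to butynol F5. The reagents of step 6 give (Z)-iodo alkenol F6, those of step 7 its triethylsilyl ether F7, and those of step 8 enyne F8.
- Union and ring closure: lithiated F8 and F4 give ynone F9 as in step 9, and the gold catalyst of step 10 gives furanone F10. PPTS in methanol frees primary allylic alcohol F11, and MnO2 in CH2Cl2 oxidises it to enal F12. CrCl2 with NiCl2 (cat.) in DMSO–THF at high dilution inserts into the C7–I bond and adds the Z-alkenyl chromium species to the C6 aldehyde. This should give 19 together with its C6 epimer F13, which is separated.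

Step 13. What may go wrong: oxygen may be delivered to the wrong face of C7=C8 or to the C4=C5 bond, or the doubly allylic carbinol may be dehydrogenated to the ketone instead of directing the oxidant. The fallback sets out from 19 and returns at 20. Alcohol 19 is oxidised on purpose (MnO2, CH2Cl2) to macrocyclic dienone F14. Weitz–Scheffer epoxidation (t-BuOOH, DBU, CH2Cl2, 0 °C) should attack the less substituted cis-enone C7=C8 and give cis-epoxy ketone F15, with the face chosen by the ring and no longer by a directing group. Chelation-controlled reduction with Zn(BH4)2 (Et2O, −20 °C) then sets C6 erythro to the epoxide and gives 20; the configuration of F15 relative to C10 is checked before going on.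

**Further compounds**
F1 | step 15 | C6 diethylphosphonoacetate of epoxy alcohol 20 | CCOP(=O)(OCC)CC(=O)O[C@@H]1/C=C(/CO[Si](C)(C)C(C)(C)C)C2=CC(=O)[C@@](C)(C[C@@H]3O[C@H]13)O2
F2 | step 15 | 11-(diethoxyphosphoryl) analogue of lactone 24 (C11 epimers) | CCOP(=O)(OCC)C1C(=O)O[C@@H]2/C=C(/CO[Si](C)(C)C(C)(C)C)C3=CC(=O)[C@@](C)(C[C@H](O)[C@@H]12)O3
F3 | step 12 | (2S,5R)-2-tert-butyl-5-[(2Z)-3-iodoprop-2-en-1-yl]-5-methyl-1,3-dioxolan-4-one | C[C@]1(C/C=C\I)O[C@H](C(C)(C)C)OC1=O
F4 | step 12 | (2R,4Z)-2-hydroxy-5-iodo-N-methoxy-N,2-dimethylpent-4-enamide | I/C=C\C[C@@](C)(O)C(=O)N(C)OC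
F5 | step 12 | 4-[(tert-butyldimethylsilyl)oxy]but-2-yn-1-ol | OCC#CCO[Si](C)(C)C(C)(C)C
F6 | step 12 | (2Z)-4-[(tert-butyldimethylsilyl)oxy]-3-iodobut-2-en-1-ol | OC/C=C(\I)CO[Si](C)(C)C(C)(C)C
F7 | step 12 | triethylsilyl ether of F6 | CC[Si](CC)(CC)OC/C=C(\I)CO[Si](C)(C)C(C)(C)C
F8 | step 12 | enyne from F7 (ethynyl in place of iodine, cis to the CH2OSiEt3 carbon) | CC[Si](CC)(CC)OC/C=C(\C#C)CO[Si](C)(C)C(C)(C)C
F9 | step 12 | α′-hydroxy ynone from F8 and F4 | I/C=C\C[C@@](C)(O)C(=O)C#C/C(CO[Si](C)(C)C(C)(C)C)=C\CO[Si](CC)(CC)CC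
F10 | step 12 | (2R)-furan-3(2H)-one with (Z)-3-iodoallyl at C10 and C6 O-triethylsilyl | I/C=C\C[C@@]1(C)OC(=CC1=O)/C(CO[Si](C)(C)C(C)(C)C)=C\CO[Si](CC)(CC)CC
F11 | step 12 | primary allylic alcohol from F10 | I/C=C\C[C@@]1(C)OC(=CC1=O)/C(CO[Si](C)(C)C(C)(C)C)=C\CO
F12 | step 12 | (Z)-enal from F11 | I/C=C\C[C@@]1(C)OC(=CC1=O)/C(CO[Si](C)(C)C(C)(C)C)=C\C=O
F13 | step 12 | C6 epimer of 19 | O[C@H]1/C=C(/CO[Si](C)(C)C(C)(C)C)C2=CC(=O)[C@@](C)(C/C=C\1)O2
F14 | step 13 | macrocyclic 4Z,7Z-dien-6-one from 19 | O=C1/C=C(/CO[Si](C)(C)C(C)(C)C)C2=CC(=O)[C@@](C)(C/C=C\1)O2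
F15 | step 13 | cis-7,8-epoxy 6-ketone | O=C1/C=C(/CO[Si](C)(C)C(C)(C)C)C2=CC(=O)[C@@](C)(C[C@@H]3O[C@H]13)O2
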